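**Retrosynthetic overview**
- The last bond is the C(sp2)–C(sp3) bond next to the furylethyl unit, made by B-alkyl Suzuki coupling of an (E)-alkenyl iodide with the 9-BBN adduct of 3-vinylfuran, so the oxidation-sensitive furan enters last.
- The alkenyl iodide comes from a terminal homopropargylic alcohol by syn-methylalumination and iodination; the alkyne comes from an enal and an allenylboronate by chiral-phosphoric-acid propargylation, which sets the allylic carbinol.
- The enal comes from an allylic benzoate of the hydroxy lactone, and this from a butenolide by C=C hydrogenation; the butenolide comes from an achiral aldehyde and α-angelica lactone by a proposed organocatalytic direct vinylogous aldol addition that sets the carbinol and the quaternary lactone carbon together.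
- The aldehyde comes from geranyl benzoate by site-selective ozonolysis of the remote trisubstituted alkene.
- Rings: the lactone ring is brought in as α-angelica lactone (step 2) and saturated in step 3; the furan ring is attached preformed in step 9; no ring is built de novo.

Assumption: the sense of asymmetric induction in step 6 is assigned by analogy with the closest catalyst–substrate pairs; if it is reversed on this substrate, the mirror-image catalyst is used. The sense in step 2 is not assigned in advance.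

**Step 1**
Reactants: 1 geranyl benzoate [(2E)-3,7-dimethylocta-2,6-dien-1-yl benzoate]
Product: 3 (2E)-3-methyl-6-oxohex-2-en-1-yl benzoate, via ozonide 2 (not isolated)
Conditions: O3 (1.0 equiv, dosed), CH2Cl2, −78 °C; then Me2S, −78 °C to rt
Reagents that add atoms: ozone, [O-][O+]=O
Why: Criegee ozonolysis with reductive work-up cleaves the electron-rich remote trisubstituted alkene in preference to the alkene deactivated by the allylic benzoate, and the transient racemic ozonide is reduced in the same flask, so 3 is achiral.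

**Step 2**
Reactants: 3 (2E)-3-methyl-6-oxohex-2-en-1-yl benzoate; 4 α-angelica lactone [5-methylfuran-2(3H)-one]
Product: 5 (2E,6R)-6-hydroxy-3-methyl-6-[(2S)-2-methyl-5-oxo-2,5-dihydrofuran-2-yl]hex-2-en-1-yl benzoate
Conditions: 4 (3 equiv), N-[3,5-bis(trifluoromethyl)phenyl]-N′-(9-deoxy-epi-quinidin-9-yl or 9-deoxy-epi-quinin-9-yl)squaramide (10 mol%, the pseudo-enantiomer that gives 5), 4 Å MS, toluene, −40 °C
Reagents that add atoms: none
Why: Proposed new method: a direct amine–squaramide-catalysed vinylogous aldol addition of α-angelica lactone to an enolisable aliphatic aldehyde, which has not been shown (closest known reaction types: bifunctional amine–squaramide or amine–thiourea direct vinylogous aldol additions of furan-2(5H)-one to aryl aldehydes, γ-selective Michael and Mannich additions of α-angelica lactone, and Mukaiyama vinylogous aldol additions of 2-silyloxyfurans); the quinuclidine nitrogen deprotonates 4 at C-3 to an ammonium 5-methylfuran-2-olate whose most nucleophilic carbon is C-5, as in 2-silyloxyfurans, while the squaramide N–H bonds hold and activate the aldehyde C=O, so that C–C bond formation at C-5 through an open transition state (formyl H over the ring, C=O anti to the ring oxygen) gives the unlike pair 6R/2′S in one event, with the conjugated butenolide as thermodynamic sink and −40 °C plus excess 4 suppressing retro-aldol, α-attack and Knoevenagel condensation.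

**Step 3**
Reactants: 5 (2E,6R)-6-hydroxy-3-methyl-6-[(2S)-2-methyl-5-oxo-2,5-dihydrofuran-2-yl]hex-2-en-1-yl benzoate
Product: 6 (2E,6R)-6-hydroxy-3-methyl-6-[(2S)-2-methyl-5-oxooxolan-2-yl]hex-2-en-1-yl benzoate
Conditions: H2 (1 atm), RhCl(PPh3)3 (5 mol%), benzene/EtOH 1:1, rt
Reagents that add atoms: none
Why: Homogeneous hydrogenation with Wilkinson's catalyst reduces the cis-disubstituted conjugated ring alkene and leaves the trisubstituted alkene and the allylic benzoate alone (as in the selective 1,2-reduction of steroidal 1,4-dien-3-ones); no stereocentre is touched, and the product can no longer undergo retro-aldol.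

**Step 4**
Reactants: 6 (2E,6R)-6-hydroxy-3-methyl-6-[(2S)-2-methyl-5-oxooxolan-2-yl]hex-2-en-1-yl benzoate
Product: 7 (5S)-5-[(1R,4E)-1,6-dihydroxy-4-methylhex-4-en-1-yl]-5-methyloxolan-2-one
Conditions: K2CO3 (0.3 equiv), MeOH, 0 °C to rt; AcOH quench
Reagents that add atoms: none
Why: Zemplén-type transesterification removes the benzoate as methyl benzoate; any methanolysis of the γ-lactone is reversible and the five-membered lactone with the gem-disubstituted carbon re-closes on neutralisation.

**Step 5**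
Reactants: 7 (5S)-5-[(1R,4E)-1,6-dihydroxy-4-methylhex-4-en-1-yl]-5-methyloxolan-2-one
Product: 8 (2E,6R)-6-hydroxy-3-methyl-6-[(2S)-2-methyl-5-oxooxolan-2-yl]hex-2-enal
Conditions: MnO2 (15 equiv), CH2Cl2, rt
Reagents that add atoms: none
Why: Manganese dioxide oxidation is selective for the allylic primary alcohol over the saturated secondary alcohol and keeps the E geometry.

**Step 6**
Reactants: 8 (2E,6R)-6-hydroxy-3-methyl-6-[(2S)-2-methyl-5-oxooxolan-2-yl]hex-2-enal; 9 allenylboronic acid pinacol ester [4,4,5,5-tetramethyl-2-(propa-1,2-dien-1-yl)-1,3,2-dioxaborolane]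
Product: 11 (5S)-5-[(1R,4E,6R)-1,6-dihydroxy-4-methylnon-4-en-8-yn-1-yl]-5-methyloxolan-2-one, via borate ester 10 (not isolated)
Conditions: 9 (1.5 equiv), (R)-TRIP [(R)-3,3′-bis(2,4,6-triisopropylphenyl)-1,1′-binaphthyl-2,2′-diyl hydrogen phosphate] (10 mol%), 4 Å MS, toluene, −20 °C; aq. NaHCO3 work-up
Reagents that add atoms: none
Why: Chiral-phosphoric-acid-catalysed propargylboration through a six-membered SE2′ transition state in which the acid hydrogen-bonds to a boronate oxygen and its P=O binds the formyl hydrogen; (R)-TRIP directs attack to the Re face of the enal and sets the 6R carbinol under catalyst control, the remote stereocentres having no influence.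

**Step 7**
Reactants: 11 (5S)-5-[(1R,4E,6R)-1,6-dihydroxy-4-methylnon-4-en-8-yn-1-yl]-5-methyloxolan-2-one
Product: 13 (5S)-5-[(1R,4E,6R,8E)-1,6-dihydroxy-9-iodo-4,8-dimethylnona-4,8-dien-1-yl]-5-methyloxolan-2-one, via alkenylalane 12 (not isolated)
Conditions: AlMe3 (6 equiv), Cp2ZrCl2 (0.3 equiv), H2O (1 equiv), CH2Cl2, −25 to 0 °C; then I2, THF, −30 °C; aq. KNaC4H4O6 work-up
Reagents that add atoms: trimethylaluminium, C[Al](C)C; iodine, II
Why: Negishi zirconium-catalysed methylalumination adds Me and Al syn across the terminal alkyne (Me to the internal carbon, as for but-3-yn-1-ol), and iodinolysis with retention gives the (E)-iodoalkene; the hydroxyls are carried as aluminium alkoxides and the trisubstituted alkene is inert.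

**Step 8**
Reactants: 14 furan-3-carbaldehyde
Product: 15 3-vinylfuran (3-ethenylfuran)
Conditions: Ph3PCH3Br, n-BuLi, Et2O, 0 °C; then 14, 0 °C to rt; distillation
Reagents that add atoms: methyltriphenylphosphonium bromide, C[P+](c1ccccc1)(c1ccccc1)c1ccccc1.[Br-]
Why: Wittig methylenation of an aromatic aldehyde with the unstabilised ylide is routine and the volatile product is separated by distillation.

**Step 9**
Reactants: 13 (5S)-5-[(1R,4E,6R,8E)-1,6-dihydroxy-9-iodo-4,8-dimethylnona-4,8-dien-1-yl]-5-methyloxolan-2-one; 15 3-vinylfuran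
Product: 17 (5S)-5-[(1R,4E,6R,8E)-11-(furan-3-yl)-1,6-dihydroxy-4,8-dimethylundeca-4,8-dien-1-yl]-5-methyloxolan-2-one, via alkylborane 16 (not isolated)
Conditions: 15 (1.6 equiv), 9-BBN (1.5 equiv), THF, 0 °C to rt; then 13, PdCl2(dppf) (10 mol%), AsPh3, Cs2CO3, DMF/H2O, rt
Reagents that add atoms: none
Why: Anti-Markovnikov hydroboration of the vinyl arene followed by B-alkyl Suzuki–Miyaura coupling joins the primary alkylborane to the alkenyl iodide with retention of the E geometry under mild base that the lactone and free hydroxyls tolerate, giving the target.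

**Compound list**
1 | geranyl benzoate, (2E)-3,7-dimethylocta-2,6-dien-1-yl benzoate | C/C(=C\COC(=O)c1ccccc1)CCC=C(C)C | starting material
2 | (2E)-5-(5,5-dimethyl-1,2,4-trioxolan-3-yl)-3-methylpent-2-en-1-yl benzoate (ozonide, racemic at the ring CH, transient) | C/C(=C\COC(=O)c1ccccc1)CCC1OOC(C)(C)O1 | intermediate
3 | (2E)-3-methyl-6-oxohex-2-en-1-yl benzoate | C/C(=C\COC(=O)c1ccccc1)CCC=O | intermediate
4 | α-angelica lactone, 5-methylfuran-2(3H)-one | CC1=CCC(=O)O1 | starting material
5 | (2E,6R)-6-hydroxy-3-methyl-6-[(2S)-2-methyl-5-oxo-2,5-dihydrofuran-2-yl]hex-2-en-1-yl benzoate | C/C(=C\COC(=O)c1ccccc1)CC[C@@H](O)[C@]2(C)C=CC(=O)O2 | intermediate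
6 | (2E,6R)-6-hydroxy-3-methyl-6-[(2S)-2-methyl-5-oxooxolan-2-yl]hex-2-en-1-yl benzoate | C/C(=C\COC(=O)c1ccccc1)CC[C@@H](O)[C@]2(C)CCC(=O)O2 | intermediate
7 | (5S)-5-[(1R,4E)-1,6-dihydroxy-4-methylhex-4-en-1-yl]-5-methyloxolan-2-one | C/C(=C\CO)CC[C@@H](O)[C@]1(C)CCC(=O)O1 | intermediate
8 | (2E,6R)-6-hydroxy-3-methyl-6-[(2S)-2-methyl-5-oxooxolan-2-yl]hex-2-enal | C/C(=C\C=O)CC[C@@H](O)[C@]1(C)CCC(=O)O1 | intermediate
9 | allenylboronic acid pinacol ester, 4,4,5,5-tetramethyl-2-(propa-1,2-dien-1-yl)-1,3,2-dioxaborolane | C=C=CB1OC(C)(C)C(C)(C)O1 | starting material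
10 | pinacol borate ester of 11 at the new (6R) carbinol oxygen | C/C(=C\[C@H](OB1OC(C)(C)C(C)(C)O1)CC#C)CC[C@@H](O)[C@]2(C)CCC(=O)O2 | intermediate
11 | (5S)-5-[(1R,4E,6R)-1,6-dihydroxy-4-methylnon-4-en-8-yn-1-yl]-5-methyloxolan-2-one | C/C(=C\[C@H](O)CC#C)CC[C@@H](O)[C@]1(C)CCC(=O)O1 | intermediate
12 | (E)-alkenyl(dimethyl)alane of 11 with both hydroxyls as dimethylaluminium alkoxides | C/C(=C\[C@H](O[Al](C)C)C/C(C)=C/[Al](C)C)CC[C@@H](O[Al](C)C)[C@]1(C)CCC(=O)O1 | intermediate
13 | (5S)-5-[(1R,4E,6R,8E)-1,6-dihydroxy-9-iodo-4,8-dimethylnona-4,8-dien-1-yl]-5-methyloxolan-2-one | C/C(=C\[C@H](O)C/C(C)=C/I)CC[C@@H](O)[C@]1(C)CCC(=O)O1 | intermediate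
14 | furan-3-carbaldehyde | O=Cc1ccoc1 | starting material
15 | 3-vinylfuran | C=Cc1ccoc1 | intermediate
16 | 9-[2-(furan-3-yl)ethyl]-9-borabicyclo[3.3.1]nonane | C(Cc1ccoc1)B1C2CCCC1CCC2 | intermediate
17 | (5S)-5-[(1R,4E,6R,8E)-11-(furan-3-yl)-1,6-dihydroxy-4,8-dimethylundeca-4,8-dien-1-yl]-5-methyloxolan-2-one | C/C(=C\[C@H](O)C/C(C)=C/CCc1ccoc1)CC[C@@H](O)[C@]1(C)CCC(=O)O1 | target

**Step count**
Total steps: 9. Longest linear sequence: 8 (steps 1 to 7 and 9, from geranyl benzoate); step 8 is a one-step side branch.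

**Steps most likely to fail, with fallbacks**

Step 2 (the proposed vinylogous aldol addition). The risks are α-attack or Knoevenagel condensation, reversibility, and insufficient control of the unlike diad. The fallback uses known chemistry, sets out from 1 and comes back at 6, replacing steps 1 to 3. Allylic oxidation of 1 (SeO2 cat., t-BuOOH, CH2Cl2, rt) gives (2E,6E)-8-hydroxy-3,7-dimethylocta-2,6-dien-1-yl benzoate F1. Appel bromination (CBr4, PPh3, CH2Cl2, 0 °C) gives (2E,6E)-8-bromo-3,7-dimethylocta-2,6-dien-1-yl benzoate F2. Alkylation of the lithium enolate of tert-butyl acetate (LiN(i-Pr)2, THF/DMPU, −78 °C) gives tert-butyl (4E,8E)-10-(benzoyloxy)-4,8-dimethyldeca-4,8-dienoate F3. Shi epoxidation (D-fructose-derived ketone, Oxone (2KHSO5·KHSO4·K2SO4), K2CO3, buffer, MeCN/dimethoxymethane, 0 °C) attacks the electron-rich alkene remote from the benzoate and gives tert-butyl 3-[(2R,3R)-3-[(3E)-5-(benzoyloxy)-3-methylpent-3-en-1-yl]-2-methyloxiran-2-yl]propanoate F4. Camphorsulfonic acid in CH2Cl2 then closes the lactone by 5-exo attack of the ester carbonyl at the tertiary epoxide carbon with inversion and loss of isobutylene, giving 6 with the same 6R/2′S configuration.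

Step 6 (propargylboration). The risks are lower enantioselectivity on a β,β-disubstituted enal and catalyst binding by the lactone and free hydroxyl. The fallback sets out from 7 and comes back at 11, replacing steps 5 and 6. Iridium-catalysed transfer-hydrogenative propargylation at the alcohol oxidation level ([Ir(cod)Cl]2, SEGPHOS enantiomer giving the 6R carbinol, 4-cyano-3-nitrobenzoic acid, Cs2CO3, 3-chloro-1-(triisopropylsilyl)prop-1-yne, THF, 70 °C) dehydrogenates only the primary allylic alcohol and gives (5S)-5-[(1R,4E,6R)-1,6-dihydroxy-4-methyl-9-(triisopropylsilyl)non-4-en-8-yn-1-yl]-5-methyloxolan-2-one F5. Desilylation with Bu4NF buffered with AcOH (THF, 0 °C) gives 11.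

Step 7 (methylalumination beside a lactone and two free hydroxyls). The risks are attack of AlMe3 on the lactone and incomplete carbometalation. The fallback avoids organoaluminium reagents, sets out from 11 and 16 and comes back at the target 17, replacing steps 7 and 9. Iodination of 16 (I2, NaOMe, THF/MeOH, 0 °C) gives 3-(2-iodoethyl)furan F6. Alkyl Sonogashira coupling of 11 with F6 ([Pd(C3H5)Cl]2, 1,3-di(1-adamantyl)imidazolium chloride, CuI, Cs2CO3, DMF/Et2O, 45 °C) gives (5S)-5-[(1R,4E,6R)-11-(furan-3-yl)-1,6-dihydroxy-4-methylundec-4-en-8-yn-1-yl]-5-methyloxolan-2-one F7. Hydroxyl-directed trans-hydrostannation ([Cp*RuCl]4 cat., Bu3SnH, CH2Cl2, rt) places tin on the alkyne carbon nearer the homopropargylic hydroxyl and gives (5S)-5-[(1R,4E,6R,8Z)-11-(furan-3-yl)-1,6-dihydroxy-4-methyl-8-(tributylstannyl)undeca-4,8-dien-1-yl]-5-methyloxolan-2-one F8. Methyl-Stille coupling with retention (MeI, Pd(PPh3)4, Cu(O2CC4H3S), [Bu4N][Ph2PO2], DMF, rt) gives 17.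

**Further compounds**
F1 | step 2 | (2E,6E)-8-hydroxy-3,7-dimethylocta-2,6-dien-1-yl benzoate | C/C(=C\COC(=O)c1ccccc1)CC/C=C(\C)CO
F2 | step 2 | (2E,6E)-8-bromo-3,7-dimethylocta-2,6-dien-1-yl benzoate | C/C(=C\COC(=O)c1ccccc1)CC/C=C(\C)CBr
F3 | step 2 | tert-butyl (4E,8E)-10-(benzoyloxy)-4,8-dimethyldeca-4,8-dienoate | C/C(=C\COC(=O)c1ccccc1)CC/C=C(\C)CCC(=O)OC(C)(C)C
F4 | step 2 | tert-butyl 3-[(2R,3R)-3-[(3E)-5-(benzoyloxy)-3-methylpent-3-en-1-yl]-2-methyloxiran-2-yl]propanoate | C/C(=C\COC(=O)c1ccccc1)CC[C@H]1O[C@]1(C)CCC(=O)OC(C)(C)C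
F5 | step 6 | (5S)-5-[(1R,4E,6R)-1,6-dihydroxy-4-methyl-9-(triisopropylsilyl)non-4-en-8-yn-1-yl]-5-methyloxolan-2-one | C/C(=C\[C@H](O)CC#C[Si](C(C)C)(C(C)C)C(C)C)CC[C@@H](O)[C@]1(C)CCC(=O)O1
F6 | step 7 | 3-(2-iodoethyl)furan | ICCc1ccoc1
F7 | step 7 | (5S)-5-[(1R,4E,6R)-11-(furan-3-yl)-1,6-dihydroxy-4-methylundec-4-en-8-yn-1-yl]-5-methyloxolan-2-one | C/C(=C\[C@H](O)CC#CCCc1ccoc1)CC[C@@H](O)[C@]2(C)CCC(=O)O2
F8 | step 7 | (5S)-5-[(1R,4E,6R,8Z)-11-(furan-3-yl)-1,6-dihydroxy-4-methyl-8-(tributylstannyl)undeca-4,8-dien-1-yl]-5-methyloxolan-2-one | C/C(=C\[C@H](O)C/C(=C/CCc1ccoc1)[Sn](CCCC)(CCCC)CCCC)CC[C@@H](O)[C@]2(C)CCC(=O)O2
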